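## Retrosynthetic overview

1. The two halves are joined last through the CH2–CH= bond (C(sp3)–C(sp2) coupling of a primary alkyl iodide with an (E)-alkenyl iodide). A final alcohol-to-ketone oxidation completes the oxepanone.
2. Right half, key step: the oxepane ether C–O bond and the tertiary C–O bond are both formed in one Lewis-acid epoxide-relay cascade of a farnesol-derived bis-epoxy tert-butyl carbonate. The oxepane closes first; the cyclohexane and a temporary cyclic carbonate follow in the same event.
3. Left half: ring A is bought (4,4-dimethylcyclohexenone) and ring B is added by a catalytic asymmetric Diels–Alder reaction with isoprene (cis fusion). The tertiary carbinol, the ketone and the exocyclic alkenyl iodide are then installed in turn.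
4. Stereocontrol: every right-half stereocentre derives from one Shi epoxide; every left-half centre derives from convex-face attack on the cis-decalin.

Assumption: the L-fructose-derived Shi ketone gives the (S)-epoxides and the (S)-oxazaborolidinium catalyst gives (4aR,8aS)-10; if a pilot run shows the opposite sense, the mirror-image catalyst is used.

## Route

Step 1
Reactants: 1 (2E,6E)-farnesol
Product: 2 tert-butyl (2E,6E)-farnesyl carbonate
Conditions: Boc2O, N-methylimidazole (cat.), toluene, 0 °C → rt
Reagents that add atoms: di-tert-butyl dicarbonate, CC(C)(C)OC(=O)OC(=O)OC(C)(C)C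
Why: Nucleophile-catalysed O-acylation of the primary allylic alcohol; the carbonate later deactivates the 2,3-alkene towards epoxidation and serves as the internal oxygen nucleophile.

Step 2
Reactants: 2 tert-butyl (2E,6E)-farnesyl carbonate
Product: 3 (6S,7S,10S)-bis-epoxy carbonate
Conditions: L-fructose-derived Shi ketone (0.5 equiv), Oxone, K2CO3, Bu4NHSO4, MeCN–DMM / aq. Na2B4O7–Na2EDTA, 0 °C
Reagents that add atoms: potassium peroxymonosulfate (Oxone), [K+].[O-]S(=O)(=O)OO
Why: Shi asymmetric epoxidation; the chiral dioxirane epoxidises the two electron-rich distal trisubstituted alkenes through the spiro transition state to give the (6S,7S) and (10S) epoxides, while the alkene next to the allylic carbonate is electronically deactivated.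

Step 3
Reactants: 3 (6S,7S,10S)-bis-epoxy carbonate
Product: 6 oxepane triol, via silyl ether cyclic carbonate 4 (not isolated), via hydroxy cyclic carbonate 5 (not isolated)
Conditions: TMSOTf (1.1 equiv), 2,6-di-tert-butyl-4-methylpyridine, CH2Cl2, −78 °C; then K2CO3, MeOH, −78 °C → rt
Reagents that add atoms: none
Why: Proposed new method: a carbonate-terminated epoxide-relay cascade (farnesyl numbering) in which TMSOTf silylates the terminal epoxide, the 6,7-epoxide oxygen opens it at the tertiary C11 (7-endo, new C11–O ether bond = oxepane), the resulting epoxonium is opened at tertiary C7 with inversion by the C2=C3 alkene through a chair transition state, and the developing tertiary cation at C3 is captured anti by the Boc carbonyl oxygen (six-membered ring, loss of isobutene), so both C–O bonds and the trans,anti-fused 5aS,6,7S,9aS array follow from the (6S,7S)-epoxide in one event; the closest known reaction types are Lewis-acid tandem oxa-/carbacyclisations of 1,5-diepoxides terminated by alkenes or enol silanes and the capture of cations by tert-butyl carbonates (iodocarbonate cyclisation), whose combination with an allylic Boc carbonate as terminator has not been shown.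

Step 4
Reactants: 6 oxepane triol
Product: 7 iodomethyl diol
Conditions: I2, PPh3, imidazole, CH2Cl2, 0 °C → rt
Reagents that add atoms: iodine, II
Why: Appel-type iodination proceeds by SN2 at the only primary carbinol; the neopentyl secondary and the tertiary alcohols do not react.

Step 5
Reactants: 8 4,4-dimethylcyclohex-2-en-1-one; 9 isoprene
Product: 10 cis-fused (4aR,8aS)-octalone
Conditions: (S)-o-tolyl-CBS oxazaborolidine (20 mol%), AlBr3 (16 mol%), CH2Cl2, −40 → −20 °C
Reagents that add atoms: none
Why: Chiral oxazaborolidinium-catalysed Diels–Alder reaction; isoprene C1 bonds to the enone β-carbon ("para" orientation), suprafacial addition gives the cis ring fusion, and the catalyst's face selection sets 4aR,8aS.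

Step 6
Reactants: 10 cis-fused (4aR,8aS)-octalone
Product: 11 exocyclic methylene diene
Conditions: Zn, CH2Br2, TiCl4, THF–CH2Cl2, 0 °C → rt
Reagents that add atoms: dibromomethane, BrCBr
Why: Takai–Lombardo methylenation is non-basic, so the epimerisable cis ring fusion next to the ketone is kept.

Step 7
Reactants: 11 exocyclic methylene diene
Product: 13 tertiary alcohol, via tertiary hydroperoxide 12 (not isolated)
Conditions: Co(acac)2 (20 mol%), PhSiH3, O2 (1 atm), i-PrOH, rt; then PPh3
Reagents that add atoms: dioxygen, O=O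
Why: Mukaiyama (hydrogen-atom-transfer) Markovnikov hydration; the 1,1-disubstituted alkene reacts faster than the trisubstituted ring alkene, and O2 traps the tertiary radical on the convex face (syn to the ring-fusion hydrogens), setting the carbinol centre as 1S.

Step 8
Reactants: 13 tertiary alcohol
Product: 15 enone, via allylic alcohol 14 (not isolated)
Conditions: SeO2 (0.5 equiv), t-BuOOH, CH2Cl2, rt; then Dess–Martin periodinane, NaHCO3, CH2Cl2
Reagents that add atoms: tert-butyl hydroperoxide, CC(C)(C)OO
Why: Selenium dioxide allylic oxidation (ene reaction then [2,3]-shift) oxygenates the ring CH2 on the more substituted alkene carbon, and Dess–Martin oxidation then gives the 2-methyl enone.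

Step 9
Reactants: 15 enone
Product: 16 saturated ketone
Conditions: H2 (1 atm), Pd/C, EtOAc, rt
Reagents that add atoms: none
Why: Heterogeneous hydrogenation adds H2 to the enone C=C from the convex face, setting C2 as R (methyl anti to the ring-fusion hydrogens) under neutral conditions that do not epimerise the α-centres.

Step 10
Reactants: 16 saturated ketone
Product: 17 (E)-alkenyl pinacol boronate
Conditions: CH2(Bpin)2 (2.5 equiv), LiTMP (2.5 equiv), THF, 0 °C; then 16, 0 °C → rt
Reagents that add atoms: bis(pinacolatoboryl)methane, CC1(C)OB(CB2OC(C)(C)C(C)(C)O2)OC1(C)C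
Why: Boron-Wittig olefination (addition of LiCH(Bpin)2, then syn B–O elimination) leaves the remaining Bpin cis to the smaller α-carbon (CHMe) and trans to the ring-fusion carbon that carries the CMe2 group, giving the E isomer.

Step 11
Reactants: 17 (E)-alkenyl pinacol boronate
Product: 18 (E)-alkenyl iodide
Conditions: NaOH (aq), I2, THF, 0 °C
Reagents that add atoms: iodine, II
Why: Iododeboronation of the hydroxide "ate" complex replaces boron by iodine with retention of alkene geometry.

Step 12
Reactants: 7 iodomethyl diol; 18 (E)-alkenyl iodide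
Product: 19 coupled secondary alcohol
Conditions: NiI2·xH2O (10 mol%), 4,4′-di-tert-butyl-2,2′-bipyridine (10 mol%), pyridine (cat.), Zn, DMPU, 60 °C
Reagents that add atoms: none
Why: Nickel-catalysed reductive cross-electrophile coupling; the primary alkyl radical from 7 is captured by the alkenyl-nickel species from 18, the alkene geometry is retained and free hydroxyl groups are tolerated.

Step 13
Reactants: 19 coupled secondary alcohol
Product: 20 CNP0232921.1
Conditions: Dess–Martin periodinane, NaHCO3, CH2Cl2, 0 °C → rt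
Reagents that add atoms: none
Why: Dess–Martin oxidation converts the only secondary alcohol into the oxepanone; the two tertiary alcohols and the trisubstituted alkene are inert under buffered conditions.

## Compound list

1 | (2E,6E)-farnesol | CC(C)=CCC/C(C)=C/CC/C(C)=C/CO | starting material
2 | tert-butyl (2E,6E)-3,7,11-trimethyldodeca-2,6,10-trien-1-yl carbonate | CC(C)=CCC/C(C)=C/CC/C(C)=C/COC(=O)OC(C)(C)C | intermediate
3 | tert-butyl (2E,6S,7S,10S)-6,7:10,11-diepoxy-3,7,11-trimethyldodec-2-en-1-yl carbonate (6,7-epoxide trans) | CC1(C)O[C@H]1CC[C@]2(C)O[C@H]2CC/C(C)=C/COC(=O)OC(C)(C)C | intermediate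
4 | 3-O-trimethylsilyl ether of 5 | O=C1OC[C@H]2[C@]3(C)CC[C@H](O[Si](C)(C)C)C(C)(C)O[C@H]3CC[C@]2(C)O1 | intermediate (not isolated)
5 | tricyclic carbonate: trans-fused (3S,5aS,9aS)-3-hydroxy-2,2,5a,7-tetramethyl-decahydro-1-benzoxepine whose 7-O (tertiary, equatorial) and 6-CH2O are joined as a trans-fused 1,3-dioxan-2-one | O=C1OC[C@H]2[C@]3(C)CC[C@H](O)C(C)(C)O[C@H]3CC[C@]2(C)O1 | intermediate (not isolated)
6 | (3S,5aS,6R,7S,9aS)-6-(hydroxymethyl)-2,2,5a,7-tetramethyldecahydro-1-benzoxepine-3,7-diol | OC[C@H]1[C@]2(C)CC[C@H](O)C(C)(C)O[C@H]2CC[C@]1(C)O | intermediate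
7 | (3S,5aS,6S,7S,9aS)-6-(iodomethyl)-2,2,5a,7-tetramethyldecahydro-1-benzoxepine-3,7-diol | IC[C@H]1[C@]2(C)CC[C@H](O)C(C)(C)O[C@H]2CC[C@]1(C)O | intermediate
8 | 4,4-dimethylcyclohex-2-en-1-one | CC1(C)CCC(=O)C=C1 | starting material
9 | isoprene (2-methylbuta-1,3-diene) | CC(=C)C=C | starting material
10 | (4aR,8aS)-4,4,6-trimethyl-3,4,4a,5,8,8a-hexahydronaphthalen-1(2H)-one (cis-fused) | CC1=CC[C@H]2[C@@H](C1)C(C)(C)CCC2=O | intermediate
11 | (4aR,8aS)-4,4,6-trimethyl-1-methylidene-1,2,3,4,4a,5,8,8a-octahydronaphthalene | CC1=CC[C@H]2[C@@H](C1)C(C)(C)CCC2=C | intermediate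
12 | (1S,4aR,8aS)-1-hydroperoxy-1,4,4,6-tetramethyl-1,2,3,4,4a,5,8,8a-octahydronaphthalene | CC1=CC[C@H]2[C@@H](C1)C(C)(C)CC[C@]2(C)OO | intermediate (not isolated)
13 | (1S,4aR,8aS)-1,4,4,6-tetramethyl-1,2,3,4,4a,5,8,8a-octahydronaphthalen-1-ol (OH syn to both ring-fusion H) | CC1=CC[C@H]2[C@@H](C1)C(C)(C)CC[C@]2(C)O | intermediate
14 | (1S,4aR,8aS)-1,4,4,6-tetramethyl-1,2,3,4,4a,5,8,8a-octahydronaphthalene-1,5-diol (C5 epimers) | CC1=CC[C@H]2[C@@H](C1O)C(C)(C)CC[C@]2(C)O | intermediate (not isolated)
15 | (4aS,5S,8aR)-5-hydroxy-2,5,8,8-tetramethyl-4a,5,6,7,8,8a-hexahydronaphthalen-1(4H)-one | CC1=CC[C@H]2[C@@H](C1=O)C(C)(C)CC[C@]2(C)O | intermediate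
16 | (2R,4aS,5S,8aR)-5-hydroxy-2,5,8,8-tetramethyloctahydronaphthalen-1(2H)-one (cis-fused) | C[C@@H]1CC[C@H]2[C@@H](C1=O)C(C)(C)CC[C@]2(C)O | intermediate
17 | (E)-alkenyl boronate: 16 with C=O replaced by C=CH–Bpin, boron cis to the CHMe carbon, ring configurations as in 16 | C[C@@H]1CC[C@H]2[C@@H](/C1=C/B3OC(C)(C)C(C)(C)O3)C(C)(C)CC[C@]2(C)O | intermediate
18 | (E)-alkenyl iodide: 16 with C=O replaced by C=CH–I, iodine cis to the CHMe carbon, ring configurations as in 16 | C[C@@H]1CC[C@H]2[C@@H](/C1=C/I)C(C)(C)CC[C@]2(C)O | intermediate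
19 | (3S,5aS,6S,7S,9aS)-6-{(2E)-2-[(2R,4aS,5S,8aR)-5-hydroxy-2,5,8,8-tetramethyloctahydronaphthalen-1(2H)-ylidene]ethyl}-2,2,5a,7-tetramethyldecahydro-1-benzoxepine-3,7-diol | C[C@@H]1CC[C@H]2[C@@H](/C1=C/C[C@H]1[C@]3(C)CC[C@H](O)C(C)(C)O[C@H]3CC[C@]1(C)O)C(C)(C)CC[C@]2(C)O | intermediate
20 | CNP0232921.1: (5aS,6S,7S,9aS)-7-hydroxy-6-{(2E)-2-[(2R,4aS,5S,8aR)-5-hydroxy-2,5,8,8-tetramethyloctahydronaphthalen-1(2H)-ylidene]ethyl}-2,2,5a,7-tetramethyloctahydro-1-benzoxepin-3(2H)-one | C[C@@H]1CC[C@H]2[C@@H](/C1=C/C[C@H]1[C@]3(C)CCC(=O)C(C)(C)O[C@H]3CC[C@]1(C)O)C(C)(C)CC[C@]2(C)O | target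

## Step count and risks

Total steps: 13. Longest linear sequence: 9 (steps 5–13, from 8 and 9 to 20); the right half needs 4 steps (1–4) before the union.

The three steps most likely to fail:

Step 3 (the proposed cascade). The allylic carbonate alkene may be too weak a nucleophile, or the cation may lose a proton before the carbonate captures it. The fallback uses known reactions only, sets out from 1 and comes back at 6. Acetylation of 1 (Ac2O, pyridine) gives (2E,6E)-farnesyl acetate F1. The same Shi epoxidation gives the (6S,7S,10S)-diepoxy acetate F2. The established alkene-terminated diepoxide cascade (TMSOTf, hindered pyridine base, CH2Cl2, −78 °C, aqueous work-up), in which the cyclohexyl cation simply loses a proton, gives after separation from its endocyclic isomers the exocyclic-methylene oxepane acetate F3. Epoxidation of the 1,1-disubstituted alkene from the equatorial face (mCPBA, NaHCO3) gives the spiro-epoxide F4. LiAlH4 opens that epoxide at CH2 and cleaves the acetate to give triol 6.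

Step 10 (boron-Wittig on a hindered ketone with two epimerisable α-centres). Enolisation may return or epimerise 16, and the E/Z ratio may be poor. The fallback sets out from 16 and comes back at 19. Wittig reaction with Ph3P=CHOMe gives the enol ether F5. Mild hydrolysis (aq. oxalic acid, THF) gives the homologous aldehyde F6. KHMDS then PhNTf2 gives the (E)-enol triflate F7, with the triflate cis to the CHMe carbon. Nickel-catalysed reductive coupling of F7 with iodide 7 then gives 19 directly, bypassing 17 and 18.

Step 12 (cross-electrophile coupling of two hindered partners). Homocoupling, β-hydride elimination or low conversion of the neopentyl-type iodide are possible. The fallback sets out from 7 (with 18) and comes back at 19. Silylation of 7 (TMSOTf, 2,6-lutidine) gives the bis-trimethylsilyl ether F8. Treatment with t-BuLi (2 equiv, −78 °C) and then B-methoxy-9-BBN gives the lithium alkyl borinate F9. B-alkyl Suzuki–Miyaura coupling with 18 (Pd(dppf)Cl2, AsPh3, Cs2CO3, DMF–H2O) gives the coupled bis-silyl ether F10. K2CO3 in MeOH removes both silyl groups to give 19.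

Further compounds
F1 | step 3 | (2E,6E)-farnesyl acetate | CC(C)=CCC/C(C)=C/CC/C(C)=C/COC(C)=O
F2 | step 3 | (2E,6S,7S,10S)-6,7:10,11-diepoxyfarnesyl acetate | CC1(C)O[C@H]1CC[C@]2(C)O[C@H]2CC/C(C)=C/COC(C)=O
F3 | step 3 | [(3S,5aS,6R,9aS)-3-hydroxy-2,2,5a-trimethyl-7-methylidenedecahydro-1-benzoxepin-6-yl]methyl acetate | CC(=O)OC[C@H]1[C@]2(C)CC[C@H](O)C(C)(C)O[C@H]2CCC1=C
F4 | step 3 | spiro-epoxide of F3 (epoxide oxygen equatorial, anti to the angular methyl) | CC(=O)OC[C@H]1[C@]2(C)CC[C@H](O)C(C)(C)O[C@H]2CC[C@@]13CO3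
F5 | step 10 | methyl enol ether of the homologated ketone 16 (E/Z mixture) | C[C@@H]1CC[C@H]2[C@@H](C1=COC)C(C)(C)CC[C@]2(C)O
F6 | step 10 | homologous aldehyde (CHO on the former carbonyl carbon, epimer mixture there) | C[C@@H]1CC[C@H]2[C@@H](C1C=O)C(C)(C)CC[C@]2(C)O
F7 | step 10 | (E)-enol triflate (OTf cis to the CHMe carbon) | C[C@@H]1CC[C@H]2[C@@H](/C1=C/OS(=O)(=O)C(F)(F)F)C(C)(C)CC[C@]2(C)O
F8 | step 12 | 3,7-bis-O-trimethylsilyl ether of 7 | IC[C@H]1[C@]2(C)CC[C@H](O[Si](C)(C)C)C(C)(C)O[C@H]2CC[C@]1(C)O[Si](C)(C)C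
F9 | step 12 | lithium B-alkyl-B-methoxy-9-borabicyclo[3.3.1]nonane borinate of F8 | [Li+].CO[B-]1(C[C@H]2[C@]3(C)CC[C@H](O[Si](C)(C)C)C(C)(C)O[C@H]3CC[C@]2(C)O[Si](C)(C)C)C4CCCC1CCC4
F10 | step 12 | 3,7-bis-O-trimethylsilyl ether of 19 | C[C@@H]1CC[C@H]2[C@@H](/C1=C/C[C@H]1[C@]3(C)CC[C@H](O[Si](C)(C)C)C(C)(C)O[C@H]3CC[C@]1(C)O[Si](C)(C)C)C(C)(C)CC[C@]2(C)O
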